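**Retrosynthetic overview**

1. Dinklagin A (18) ⇐ 7-O-TIPS flavanone 17 ⇐ flavan-4-ol 16 ⇐ (2S,4S)-4-methoxyflavan 15. The C4 ketone is carried as a labile benzylic methyl ether and the 7-OH as a TIPS ether.
2. Key disconnection in ring C (the dihydropyranone), at O1–C2 and C3–C4. O1, C8a, C4a and C4 are the heterodiene of a 4-methoxy ortho-quinone methide made from salicylaldehyde 11 and trimethyl orthoformate. C2–C3 is the vinyl group of chromene 7; the chromene oxygen para to it makes C3 the nucleophile and lets C2 carry the charge.
3. 11 ⇐ 5-bromo-2,4-dihydroxybenzaldehyde (4-O-silylation, Stille prenylation). 7 ⇐ 4-hydroxybenzaldehyde (propargyl ether, Claisen cyclisation, Wittig methylenation).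
4. Ring order: both benzene rings are bought; the 2H-pyran ring of the chromene is closed first (step 2) and ring C last (step 6).

Key step: step 6

Remark: 5-bromo-2,4-dihydroxybenzaldehyde (8) is taken as a catalogue compound (otherwise one bromination of 2,4-dihydroxybenzaldehyde with Br2/AcOH), and because the sense of induction of the chiral acid in step 6 cannot be assigned in advance, the catalyst is defined as the enantiomer that gives the (2S) series, as established by a first run.

**Route**

Step 1
Reactants: 1 4-hydroxybenzaldehyde; 2 3-chloro-3-methylbut-1-yne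
Product: 3 4-[(2-methylbut-3-yn-2-yl)oxy]benzaldehyde
Conditions: K2CO3, KI (cat.), CuI (cat.), acetone, reflux
Reagents that add atoms: none
Why: Copper-assisted O-alkylation of the phenoxide by the tertiary propargylic chloride should give the 1,1-dimethylpropargyl aryl ether, the standard entry to 2,2-dimethylchromenes.

Step 2
Reactants: 3 4-[(2-methylbut-3-yn-2-yl)oxy]benzaldehyde
Product: 6 2,2-dimethyl-2H-chromene-6-carbaldehyde, via allenylphenol 4 (not isolated), via vinyl quinone methide 5 (not isolated)
Conditions: PhNEt2, 190 °C
Reagents that add atoms: none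
Why: Aromatic propargyl Claisen rearrangement to the ortho-allenylphenol, 1,5-hydrogen shift and 6π oxa-electrocyclisation close the 2H-pyran ring, and since the para aldehyde leaves both ortho positions equivalent only one regioisomer can form.

Step 3
Reactants: 6 2,2-dimethyl-2H-chromene-6-carbaldehyde
Product: 7 2,2-dimethyl-6-vinyl-2H-chromene
Conditions: Ph3PCH3Br, KOtBu, THF, 0 °C to rt; product stored cold with a trace of BHT
Reagents that add atoms: methyltriphenylphosphonium bromide, C[P+](c1ccccc1)(c1ccccc1)c1ccccc1.[Br-]
Why: Wittig methylenation of the aromatic aldehyde with the non-stabilised ylide should proceed cleanly, the chromene alkene and the ether being inert to it.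

Step 4
Reactants: 8 5-bromo-2,4-dihydroxybenzaldehyde
Product: 9 5-bromo-2-hydroxy-4-[(triisopropylsilyl)oxy]benzaldehyde
Conditions: TIPSCl (1.05 equiv), imidazole, CH2Cl2, 0 °C
Reagents that add atoms: triisopropylsilyl chloride, CC(C)[Si](Cl)(C(C)C)C(C)C
Why: Selective phenol silylation is expected at O4, because the 4-OH is the more acidic and is not hydrogen-bonded, whereas the 2-OH is chelated to the formyl group.

Step 5
Reactants: 9 5-bromo-2-hydroxy-4-[(triisopropylsilyl)oxy]benzaldehyde; 10 tributyl(3-methylbut-2-en-1-yl)stannane
Product: 11 2-hydroxy-5-(3-methylbut-2-en-1-yl)-4-[(triisopropylsilyl)oxy]benzaldehyde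
Conditions: Pd(PPh3)4 (5 mol %), DMF, 100 °C
Reagents that add atoms: none
Why: Stille cross-coupling, in which reductive elimination from the aryl(prenyl)palladium species should occur at the unsubstituted allyl terminus (further favoured by the bulky ortho OTIPS group) to give the linear prenyl arene, while the neutral, fluoride-free conditions spare the silyl ether, the chelated phenol and the aldehyde.

Step 6
Reactants: 11 2-hydroxy-5-(3-methylbut-2-en-1-yl)-4-[(triisopropylsilyl)oxy]benzaldehyde; 12 trimethyl orthoformate; 7 2,2-dimethyl-6-vinyl-2H-chromene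
Product: 15 (2S,4S)-2-(2,2-dimethyl-2H-chromen-6-yl)-4-methoxy-6-(3-methylbut-2-en-1-yl)-7-[(triisopropylsilyl)oxy]chromane, via dimethyl acetal 13 (not isolated), via methoxy ortho-quinone methide 14 (not isolated)
Conditions: 3,3'-bis(2,4,6-triisopropylphenyl)-BINOL N-triflylphosphoramide (10 mol %) of the handedness that delivers (2S,4S)-15, 12 (2 equiv), 5 Å MS, toluene, −40 °C, slow addition of 7 (1.5 equiv)
Reagents that add atoms: none
Why: Proposed new method: the acid converts 11 and 12 into acetal 13 and ionises it with loss of methanol to the 4-methoxy ortho-quinone methide 14 (reacting as its O-protonated oxocarbenium form), which stays hydrogen-bonded through the phenolic O–H to the chiral phosphoramide anion, after which the terminal vinyl carbon of 7 adds to C4 and O1 collapses on the developing para-alkoxybenzylic cation at C2 in an asynchronous inverse-electron-demand hetero-Diels–Alder reaction. The closest known reaction types are the Lewis-acid three-component chroman synthesis from salicylaldehydes, orthoformates and alkenes and the chiral phosphoric acid catalysed [4+2] additions of ortho-quinone methides to styrenes; their combination in an enantioselective three-component form is not established. The chroman ring (ring C) closes as the six-membered ring of the [4+2] process, the C3–C4 bond leading and the O1–C2 bond following within the ion pair. C2 is controlled by the chiral anion, which blocks one face of the bound heterodiene so that the styrene is taken up on the face leading to (2S), and C4 follows from the endo arrangement that places aryl and methoxy cis (both pseudo-equatorial) and is erased in step 8. The step needs reaction at the vinyl group only: it is terminal, unhindered and conjugated to the para ring oxygen, whereas the chromene C3=C4 bond is shielded by the gem-dimethyl carbon and the prenyl alkene offers no benzylic stabilisation. The free 2-OH anchors the catalyst, the 7-OTIPS donor allows ionisation of the acetal at a temperature at which the less ionisable product 15 persists, and the minor 2,4-trans isomer is removed by chromatography.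

Step 7
Reactants: 15 (2S,4S)-4-methoxyflavan
Product: 16 (2S,4RS)-2-(2,2-dimethyl-2H-chromen-6-yl)-6-(3-methylbut-2-en-1-yl)-7-[(triisopropylsilyl)oxy]chroman-4-ol
Conditions: PPTS (20 mol %), acetone–H2O 4:1, high dilution, rt
Reagents that add atoms: water, O
Why: Acid-catalysed SN1 solvolysis of a benzylic methyl ether whose cation is stabilised by the ortho ring oxygen and the para silyloxy group should exchange OMe for OH under weak acid, while the less basic C2–O1 aryl ether, the TIPS ether and the alkenes stay intact; the C4 epimer mixture is of no consequence.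

Step 8
Reactants: 16 (2S,4RS)-flavan-4-ol
Product: 17 (2S)-2-(2,2-dimethyl-2H-chromen-6-yl)-6-(3-methylbut-2-en-1-yl)-7-[(triisopropylsilyl)oxy]chroman-4-one
Conditions: Dess–Martin periodinane, pyridine, CH2Cl2, 0 °C to rt
Reagents that add atoms: none
Why: Dess–Martin oxidation of the secondary benzylic alcohol under pyridine buffering should converge both C4 epimers on one ketone without acid that could ionise C4 or base that could open the flavanone by retro-oxa-Michael reaction.

Step 9
Reactants: 17 (2S)-7-O-TIPS flavanone
Product: 18 Dinklagin A, (2S)-2-(2,2-dimethyl-2H-chromen-6-yl)-7-hydroxy-6-(3-methylbut-2-en-1-yl)chroman-4-one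
Conditions: TBAF, AcOH (1:1), THF, 0 °C
Reagents that add atoms: none
Why: Fluoride-mediated desilylation of an aryl silyl ether para to the ketone (a vinylogous silyl ester, hence very labile) should be fast, and acetic acid keeps the medium non-basic so that C2 is not racemised through the ring-opened 2'-hydroxychalcone.

**Compound list**

1 | 4-hydroxybenzaldehyde | O=Cc1ccc(O)cc1 | starting material
2 | 3-chloro-3-methylbut-1-yne | CC(C)(Cl)C#C | starting material
3 | 4-[(2-methylbut-3-yn-2-yl)oxy]benzaldehyde | O=Cc1ccc(OC(C)(C)C#C)cc1 | intermediate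
4 | 4-hydroxy-3-(3-methylbuta-1,2-dien-1-yl)benzaldehyde (allenylphenol, not isolated) | O=Cc1ccc(O)c(C=C=C(C)C)c1 | intermediate
5 | 3-(3-methylbut-2-en-1-ylidene)-4-oxocyclohexa-1,5-diene-1-carbaldehyde (vinyl quinone methide, not isolated, alkene geometry not defined) | O=C1C=CC(C=O)=CC1=CC=C(C)C | intermediate
6 | 2,2-dimethyl-2H-chromene-6-carbaldehyde | O=Cc1ccc2c(c1)C=CC(C)(C)O2 | intermediate
7 | 2,2-dimethyl-6-vinyl-2H-chromene | C=Cc1ccc2c(c1)C=CC(C)(C)O2 | intermediate
8 | 5-bromo-2,4-dihydroxybenzaldehyde | O=Cc1cc(Br)c(O)cc1O | starting material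
9 | 5-bromo-2-hydroxy-4-[(triisopropylsilyl)oxy]benzaldehyde | O=Cc1cc(Br)c(O[Si](C(C)C)(C(C)C)C(C)C)cc1O | intermediate
10 | tributyl(3-methylbut-2-en-1-yl)stannane | CCCC[Sn](CCCC)(CCCC)CC=C(C)C | starting material
11 | 2-hydroxy-5-(3-methylbut-2-en-1-yl)-4-[(triisopropylsilyl)oxy]benzaldehyde | O=Cc1cc(CC=C(C)C)c(O[Si](C(C)C)(C(C)C)C(C)C)cc1O | intermediate
12 | trimethyl orthoformate | COC(OC)OC | starting material
13 | 2-(dimethoxymethyl)-4-(3-methylbut-2-en-1-yl)-5-[(triisopropylsilyl)oxy]phenol (dimethyl acetal, not isolated) | COC(OC)c1cc(CC=C(C)C)c(O[Si](C(C)C)(C(C)C)C(C)C)cc1O | intermediate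
14 | 6-(methoxymethylidene)-4-(3-methylbut-2-en-1-yl)-3-[(triisopropylsilyl)oxy]cyclohexa-2,4-dien-1-one (ortho-quinone methide, not isolated, alkene geometry not defined) | COC=C1C=C(CC=C(C)C)C(O[Si](C(C)C)(C(C)C)C(C)C)=CC1=O | intermediate
15 | (2S,4S)-2-(2,2-dimethyl-2H-chromen-6-yl)-4-methoxy-6-(3-methylbut-2-en-1-yl)-7-[(triisopropylsilyl)oxy]chromane (2,4-cis) | CC(C)=CCc1cc2c(cc1O[Si](C(C)C)(C(C)C)C(C)C)O[C@H](c1ccc3c(c1)C=CC(C)(C)O3)C[C@@H]2OC | intermediate
16 | (2S,4RS)-2-(2,2-dimethyl-2H-chromen-6-yl)-6-(3-methylbut-2-en-1-yl)-7-[(triisopropylsilyl)oxy]chroman-4-ol (C4 epimer mixture) | CC(C)=CCc1cc2c(cc1O[Si](C(C)C)(C(C)C)C(C)C)O[C@H](c1ccc3c(c1)C=CC(C)(C)O3)CC2O | intermediate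
17 | (2S)-2-(2,2-dimethyl-2H-chromen-6-yl)-6-(3-methylbut-2-en-1-yl)-7-[(triisopropylsilyl)oxy]chroman-4-one | CC(C)=CCc1cc2c(cc1O[Si](C(C)C)(C(C)C)C(C)C)O[C@H](c1ccc3c(c1)C=CC(C)(C)O3)CC2=O | intermediate
18 | Dinklagin A, (2S)-2-(2,2-dimethyl-2H-chromen-6-yl)-7-hydroxy-6-(3-methylbut-2-en-1-yl)chroman-4-one | CC(C)=CCc1cc2c(cc1O)O[C@H](c1ccc3c(c1)C=CC(C)(C)O3)CC2=O | target

**Step count**

Total step count: 9.
Longest linear sequence: 7 steps (steps 1, 2, 3, 6, 7, 8, 9, from 4-hydroxybenzaldehyde).

**Steps most likely to fail**

1. Step 6 (proposed new method). Facial discrimination may be poor if the ion pair between the oxocarbenium/quinone methide and the chiral anion is loosely organised. The para-alkoxystyrene may oligomerise cationically, or the product may ionise again at C4 and eliminate or add a second alkene. Fallback with known chemistry, setting out from 11 (with 12 and 7) and coming back at 15: the three-component reaction is run in its established racemic Lewis-acid form (Sc(OTf)3, 10 mol %, CH2Cl2, rt). This should give the racemic 2,4-cis 4-methoxyflavan, that is 15 together with its mirror image, (2R,4R)-2-(2,2-dimethyl-2H-chromen-6-yl)-4-methoxy-6-(3-methylbut-2-en-1-yl)-7-[(triisopropylsilyl)oxy]chromane F1. The two are separated by preparative HPLC on a polysaccharide chiral stationary phase, and 15 re-enters the route at step 7.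

2. Step 5. Coupling may occur in part through the substituted allyl terminus to give the reverse-prenyl isomer. Oxidative addition at the hindered, electron-rich bromide may be slow, and some allyl transfer to the aldehyde is conceivable. Fallback setting out from 9 and coming back at 11: Stille coupling of 9 with allyltributylstannane (Pd(PPh3)4, DMF, 100 °C), which has no regiochemical ambiguity, should give 5-allyl-2-hydroxy-4-[(triisopropylsilyl)oxy]benzaldehyde F2. Olefin cross-metathesis of F2 with excess 2-methylbut-2-ene (Grubbs second-generation catalyst, CH2Cl2, 40 °C) then installs the trisubstituted alkene and delivers 11.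

3. Step 7. The C4 cation may lose a proton to give the flav-3-ene, or alkylate the electron-rich C8 position of a second molecule, faster than it is trapped by water. Fallback setting out from 15 and coming back at 17: the C4–H bond is oxidised directly with DDQ in CH2Cl2/pH 7 buffer at 0 °C. Hydride abstraction at the doubly oxygen-activated C4 gives a methoxy-stabilised cation, water adds, and the hemiketal collapses to the ketone 17, so neither the carbinol nor a free C4 benzylic cation is involved. This fallback makes no compound outside the compound list (F0).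

**Further compounds**

F1 | step 6 | (2R,4R)-2-(2,2-dimethyl-2H-chromen-6-yl)-4-methoxy-6-(3-methylbut-2-en-1-yl)-7-[(triisopropylsilyl)oxy]chromane (enantiomer of 15) | CC(C)=CCc1cc2c(cc1O[Si](C(C)C)(C(C)C)C(C)C)O[C@@H](c1ccc3c(c1)C=CC(C)(C)O3)C[C@H]2OC
F2 | step 5 | 5-allyl-2-hydroxy-4-[(triisopropylsilyl)oxy]benzaldehyde | C=CCc1cc(C=O)c(O)cc1O[Si](C(C)C)(C(C)C)C(C)C
F0 | step 7 | none | none
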